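**Retrosynthetic overview**

1. Target ⇐ hydrogenolysis of its octadeca-O-benzyl ether; the all-cis upper unit ⇐ C3 inversion (ketone, then β-face hydride) of a catechin-type upper unit whose C4–C8 bond (4α) is trans to the 3-OH.
2. Lower interflavan bond ⇐ Lewis-acid substitution of a C4–O ether at the chain end of a catechin–(epicatechin gallate) dimer by C8 of benzylated epicatechin gallate.
3. Key disconnection: that C4–O bond ⇐ site-selective benzylic C–H etherification of the dimer (C–H → C–O, 4β).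
4. Upper interflavan bond ⇐ the same C4–O etherification on benzylated (+)-catechin, then substitution by C8 of benzylated epicatechin gallate, itself from benzylated (−)-epicatechin and tri-O-benzylgallic acid.
5. Ring order: no ring is built; all eleven rings arrive intact in (−)-epicatechin (used twice), (+)-catechin and 3,4,5-tris(benzyloxy)benzoic acid (used twice); the upper interflavan bond is made first, then the lower one.

Assumption: the target is taken exactly as drawn (upper unit 2α-aryl, 3α-OH, 4α interflavan bond, all cis; middle and lower units (−)-epicatechin 3-O-gallate joined 4β→8), and (−)-epicatechin, (+)-catechin and 3,4,5-tris(benzyloxy)benzoic acid are counted as commercial starting materials.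

**Route**

Step 1
Reactants: 1 (−)-epicatechin
Product: 2 5,7,3′,4′-tetra-O-benzyl-(−)-epicatechin
Conditions: BnBr (4.8 equiv), K2CO3, dry DMF, 0 °C to rt, argon
Reagents that add atoms: benzyl bromide, BrCc1ccccc1
Why: Williamson etherification of the four phenols with a weak carbonate base, which does not deprotonate the aliphatic 3-OH and leaves both stereocentres untouched.

Step 2
Reactants: 2 5,7,3′,4′-tetra-O-benzyl-(−)-epicatechin; 3 3,4,5-tris(benzyloxy)benzoic acid (1.3 equiv)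
Product: 4 hepta-O-benzyl-(−)-epicatechin 3-O-gallate
Conditions: DCC (1.5 equiv), DMAP (0.5 equiv), CH2Cl2, rt
Reagents that add atoms: none
Why: Steglich esterification acylates the 3-OH at oxygen, so C3 keeps its configuration and no new stereocentre is formed.

Step 3
Reactants: 5 (+)-catechin
Product: 6 5,7,3′,4′-tetra-O-benzyl-(+)-catechin
Conditions: BnBr (4.8 equiv), K2CO3, DMF, rt
Reagents that add atoms: benzyl bromide, BrCc1ccccc1
Why: Williamson etherification of the four phenols; K2CO3 does not deprotonate the aliphatic 3-OH, which stays free.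

Step 4
Reactants: 6 5,7,3′,4′-tetra-O-benzyl-(+)-catechin
Product: 7 (2R,3S,4S)-tetra-O-benzyl-4-(2-ethoxyethoxy)catechin (4β-ether)
Conditions: DDQ (2 equiv), EtOCH2CH2OH, CH2Cl2, rt
Reagents that add atoms: 2-ethoxyethanol, CCOCCO
Why: DDQ-mediated oxidative benzylic etherification: hydride abstraction at C4 gives a cation stabilised by the 5- and 7-oxygens of ring A, and the alcohol adds axially from the β-face to give the 4β-ether.

Step 5
Reactants: 7 (2R,3S,4S)-tetra-O-benzyl-4-(2-ethoxyethoxy)catechin; 4 hepta-O-benzyl-(−)-epicatechin 3-O-gallate (3 equiv, excess recovered)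
Product: 8 [tetra-O-benzylcatechin]-(4α→8)-[hepta-O-benzylepicatechin 3-O-gallate]
Conditions: TMSOTf (0.2 equiv), CH2Cl2, −78 °C
Reagents that add atoms: none
Why: Lewis-acid SN1 substitution (Friedel–Crafts-type interflavan coupling): the C4 cation is attacked by the most nucleophilic position, C8, of 4 on the face opposite the 3β-oxygen, which sets the 3,4-trans (4α) stereocentre.

Step 6
Reactants: 8 [tetra-O-benzylcatechin]-(4α→8)-[hepta-O-benzylepicatechin 3-O-gallate]
Product: 9 dimer 8 carrying a 4β-(2-ethoxyethoxy) group on C4 of the lower (epicatechin gallate) unit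
Conditions: DDQ (1.5 equiv), EtOCH2CH2OH (10 equiv), CH2Cl2, 0 °C to rt
Reagents that add atoms: 2-ethoxyethanol, CCOCCO
Why: Proposed new method: site-selective oxidative C–H etherification at the chain-end C4 of an already 4→8-linked flavan dimer; DDQ forms its charge-transfer complex with the more electron-rich, C8-alkylated ring A of the lower unit and removes a hydride from that unhindered CH2 group, with the 3-O-galloyl carbonyl assisting from the α-face (acyloxonium), whereas the only C4–H of the upper unit is tertiary and wedged between its own ring A and the di-ortho-substituted aryl of the lower unit, which blocks DDQ stacking and cannot turn coplanar to stabilise a cation; 2-ethoxyethanol then adds axially on the β-face, trans to the ester, setting the 4β C–O stereocentre; the closest known reaction type is the DDQ-mediated benzylic C4–H alkoxylation of monomeric O-benzylated flavan-3-ols, which has not been shown on an oligomer or next to a 3-O-galloyl ester.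

Step 7
Reactants: 9 dimer 4β-(2-ethoxyethyl) ether; 4 hepta-O-benzyl-(−)-epicatechin 3-O-gallate (3 equiv, excess recovered)
Product: 10 benzylated (4α→8),(4β→8)-linked trimer with catechin-type upper unit
Conditions: TMSOTf (0.2 equiv), CH2Cl2, −78 to −40 °C
Reagents that add atoms: none
Why: Friedel–Crafts-type interflavan coupling: the ionised C4 is shielded on the α-face by the participating 3α-O-galloyl group, so C8 of 4 (in excess, to outcompete ring A of the dimer itself) adds on the β-face and sets the 3,4-trans (4β) stereocentre.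

Step 8
Reactants: 10 benzylated trimer with catechin-type upper unit
Product: 11 the same trimer with the upper-unit C3 oxidised to the ketone
Conditions: Dess–Martin periodinane (3 equiv), CH2Cl2, rt
Reagents that add atoms: none
Why: Dess–Martin oxidation of the only free hydroxyl; the non-basic conditions preserve the 2,4-cis-diaryl (diequatorial) arrangement next to the ketone.

Step 9
Reactants: 11 upper-unit 3-ketone
Product: 12 octadeca-O-benzyl ether of the target (upper unit all-cis: 2α-aryl, 3α-OH, 4α-aryl)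
Conditions: LiBH(s-Bu)3 (3 equiv), LiBr, THF, −78 °C
Reagents that add atoms: none
Why: Diastereoselective ketone reduction: the bulky hydride attacks equatorially from the β-face, as in the established flavan-3-one to epicatechin reduction, giving the axial 3α-OH cis to both equatorial aryl groups, while the hindered aryl esters survive at −78 °C.

Step 10
Reactants: 12 octadeca-O-benzyl ether of the target
Product: 13 target
Conditions: H2 (1 atm), Pd(OH)2 on carbon, THF/MeOH/H2O, rt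
Reagents that add atoms: none
Why: Catalytic hydrogenolysis removes all eighteen benzyl ethers under neutral conditions that leave the gallate esters, the chroman C2–O bonds and the interflavan bonds intact.

**Compound list**

1 | (−)-epicatechin, (2R,3R) | O[C@@H]1Cc2c(O)cc(O)cc2O[C@@H]1c1ccc(O)c(O)c1 | starting material

2 | 5,7,3′,4′-tetra-O-benzyl-(−)-epicatechin, (2R,3R), free 3-OH | O[C@@H]1Cc2c(OCc5ccccc5)cc(OCc5ccccc5)cc2O[C@@H]1c1ccc(OCc5ccccc5)c(OCc5ccccc5)c1 | intermediate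

3 | 3,4,5-tris(benzyloxy)benzoic acid | OC(=O)c1cc(OCc2ccccc2)c(OCc2ccccc2)c(OCc2ccccc2)c1 | starting material

4 | hepta-O-benzyl-(−)-epicatechin 3-O-gallate, (2R,3R) | O=C(O[C@@H]1Cc2c(OCc5ccccc5)cc(OCc5ccccc5)cc2O[C@@H]1c1ccc(OCc5ccccc5)c(OCc5ccccc5)c1)c1cc(OCc5ccccc5)c(OCc5ccccc5)c(OCc5ccccc5)c1 | intermediate

5 | (+)-catechin, (2R,3S) | O[C@H]1Cc2c(O)cc(O)cc2O[C@@H]1c1ccc(O)c(O)c1 | starting material

6 | 5,7,3′,4′-tetra-O-benzyl-(+)-catechin, (2R,3S), free 3-OH | O[C@H]1Cc2c(OCc5ccccc5)cc(OCc5ccccc5)cc2O[C@@H]1c1ccc(OCc5ccccc5)c(OCc5ccccc5)c1 | intermediate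

7 | (2R,3S,4S)-5,7,3′,4′-tetra-O-benzyl-4-(2-ethoxyethoxy)catechin, 4β-ether cis to the 3-OH | O[C@H]1[C@@H](OCCOCC)c2c(OCc5ccccc5)cc(OCc5ccccc5)cc2O[C@@H]1c1ccc(OCc5ccccc5)c(OCc5ccccc5)c1 | intermediate

8 | [tetra-O-benzylcatechin]-(4α→8)-[hepta-O-benzylepicatechin 3-O-gallate]; upper unit 2α-aryl, 3β-OH, 4α-aryl (all trans); lower unit 2R,3R | O=C(O[C@@H]1Cc2c(OCc5ccccc5)cc(OCc5ccccc5)c([C@@H]3c4c(OCc5ccccc5)cc(OCc5ccccc5)cc4O[C@H](c4ccc(OCc5ccccc5)c(OCc5ccccc5)c4)[C@H]3O)c2O[C@@H]1c1ccc(OCc5ccccc5)c(OCc5ccccc5)c1)c1cc(OCc5ccccc5)c(OCc5ccccc5)c(OCc5ccccc5)c1 | intermediate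

9 | dimer 8 with a 4β-(2-ethoxyethoxy) group on C4 of the lower unit, trans to its 3α-O-galloyl group | O=C(O[C@@H]1[C@@H](OCCOCC)c2c(OCc5ccccc5)cc(OCc5ccccc5)c([C@@H]3c4c(OCc5ccccc5)cc(OCc5ccccc5)cc4O[C@H](c4ccc(OCc5ccccc5)c(OCc5ccccc5)c4)[C@H]3O)c2O[C@@H]1c1ccc(OCc5ccccc5)c(OCc5ccccc5)c1)c1cc(OCc5ccccc5)c(OCc5ccccc5)c(OCc5ccccc5)c1 | intermediate

10 | benzylated (4α→8),(4β→8)-linked trimer with catechin-type upper unit; upper unit 3β-OH free | O=C(O[C@@H]1[C@@H](c2c(OCc5ccccc5)cc(OCc5ccccc5)c3c2O[C@H](c2ccc(OCc5ccccc5)c(OCc5ccccc5)c2)[C@H](OC(=O)c2cc(OCc5ccccc5)c(OCc5ccccc5)c(OCc5ccccc5)c2)C3)c2c(OCc5ccccc5)cc(OCc5ccccc5)c([C@@H]3c4c(OCc5ccccc5)cc(OCc5ccccc5)cc4O[C@H](c4ccc(OCc5ccccc5)c(OCc5ccccc5)c4)[C@H]3O)c2O[C@@H]1c1ccc(OCc5ccccc5)c(OCc5ccccc5)c1)c1cc(OCc5ccccc5)c(OCc5ccccc5)c(OCc5ccccc5)c1 | intermediate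

11 | trimer 10 with the upper-unit C3 as a ketone (2α-aryl and 4α-aryl cis to each other) | O=C(O[C@@H]1[C@@H](c2c(OCc5ccccc5)cc(OCc5ccccc5)c3c2O[C@H](c2ccc(OCc5ccccc5)c(OCc5ccccc5)c2)[C@H](OC(=O)c2cc(OCc5ccccc5)c(OCc5ccccc5)c(OCc5ccccc5)c2)C3)c2c(OCc5ccccc5)cc(OCc5ccccc5)c([C@@H]3c4c(OCc5ccccc5)cc(OCc5ccccc5)cc4O[C@H](c4ccc(OCc5ccccc5)c(OCc5ccccc5)c4)C3=O)c2O[C@@H]1c1ccc(OCc5ccccc5)c(OCc5ccccc5)c1)c1cc(OCc5ccccc5)c(OCc5ccccc5)c(OCc5ccccc5)c1 | intermediate

12 | octadeca-O-benzyl ether of the target; upper unit 2α-aryl, 3α-OH, 4α-aryl (all cis) | O=C(O[C@@H]1[C@@H](c2c(OCc5ccccc5)cc(OCc5ccccc5)c3c2O[C@H](c2ccc(OCc5ccccc5)c(OCc5ccccc5)c2)[C@H](OC(=O)c2cc(OCc5ccccc5)c(OCc5ccccc5)c(OCc5ccccc5)c2)C3)c2c(OCc5ccccc5)cc(OCc5ccccc5)c([C@@H]3c4c(OCc5ccccc5)cc(OCc5ccccc5)cc4O[C@H](c4ccc(OCc5ccccc5)c(OCc5ccccc5)c4)[C@@H]3O)c2O[C@@H]1c1ccc(OCc5ccccc5)c(OCc5ccccc5)c1)c1cc(OCc5ccccc5)c(OCc5ccccc5)c(OCc5ccccc5)c1 | intermediate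

13 | CNP0279403.2 | O=C(O[C@@H]1[C@@H](c2c(O)cc(O)c3c2O[C@H](c2ccc(O)c(O)c2)[C@H](OC(=O)c2cc(O)c(O)c(O)c2)C3)c2c(O)cc(O)c([C@@H]3c4c(O)cc(O)cc4O[C@H](c4ccc(O)c(O)c4)[C@@H]3O)c2O[C@@H]1c1ccc(O)c(O)c1)c1cc(O)c(O)c(O)c1 | target

**Step count and risks**

Total steps: 10. Longest linear sequence: 8 (steps 3 to 10 from (+)-catechin, or steps 1, 2 and 5 to 10 from (−)-epicatechin).

Three steps most likely to fail:

Step 6 (the proposed new chain-end C–H etherification). DDQ may also abstract the tertiary C4–H of the upper unit or over-oxidise. The fallback uses known chemistry, sets out from 2 and comes back at 10. DDQ/2-ethoxyethanol etherification of monomer 2, where the reaction is established, gives (2R,3R,4S)-5,7,3′,4′-tetra-O-benzyl-4-(2-ethoxyethoxy)epicatechin F1. Esterification of its 3-OH with acid 3 (DCC, DMAP, CH2Cl2) gives hepta-O-benzyl-4β-(2-ethoxyethoxy)epicatechin 3-O-gallate F2. TMSOTf coupling of F2 with excess 4 at −78 °C gives the lower dimer [hepta-O-benzylepicatechin 3-O-gallate]-(4β→8)-[hepta-O-benzylepicatechin 3-O-gallate] F3. TMSOTf coupling of F3, which reacts at C8 of its upper unit, with monomeric ether 7 then gives 10. This path replaces steps 5 to 7 but needs the dimer, not the monomer, in excess.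

Step 7 (coupling of the dimeric ether). A hard Lewis acid may also cleave the upper interflavan bond, or the hindered cation may react sluggishly or with ring A of another dimer molecule. The fallback sets out from 9 and comes back at 10. The ether is exchanged with 2-mercaptobenzothiazole and BF3·OEt2 in CH2Cl2 to give the dimer 4β-(benzothiazol-2-ylthio) ether F4. The soft, thiophilic salt AgBF4 in THF/CH2Cl2 at 0 °C then activates only the C–S bond and, with 4, gives 10.

Step 9 (C3 inversion on the trimer). The crowded ketone of 11 may react slowly, epimerise at C2 or C4, or the hydride may attack one of the two gallate esters. The fallback moves the inversion to the dimer stage, where the molecule is smaller and carries one ester; it sets out from 8 and comes back at 12. Dess–Martin oxidation of 8 gives the dimer with the upper-unit C3 as a ketone F5. Reduction with LiBH(s-Bu)3 and LiBr at −78 °C gives [tetra-O-benzylepicatechin]-(4α→8)-[hepta-O-benzylepicatechin 3-O-gallate] F6, whose C3 epimers are still separable at this size. Etherification of F6 as in step 6 gives its lower-unit 4β-(2-ethoxyethyl) ether F7. TMSOTf coupling of F7 with excess 4 then gives 12 directly, without steps 8 and 9 on the trimer.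

**Further compounds**

F1 | step 6 | (2R,3R,4S)-5,7,3′,4′-tetra-O-benzyl-4-(2-ethoxyethoxy)epicatechin | O[C@@H]1[C@@H](OCCOCC)c2c(OCc5ccccc5)cc(OCc5ccccc5)cc2O[C@@H]1c1ccc(OCc5ccccc5)c(OCc5ccccc5)c1

F2 | step 6 | hepta-O-benzyl-4β-(2-ethoxyethoxy)epicatechin 3-O-gallate | O=C(O[C@@H]1[C@@H](OCCOCC)c2c(OCc5ccccc5)cc(OCc5ccccc5)cc2O[C@@H]1c1ccc(OCc5ccccc5)c(OCc5ccccc5)c1)c1cc(OCc5ccccc5)c(OCc5ccccc5)c(OCc5ccccc5)c1

F3 | step 6 | [hepta-O-benzylepicatechin 3-O-gallate]-(4β→8)-[hepta-O-benzylepicatechin 3-O-gallate] | O=C(O[C@@H]1[C@@H](c2c(OCc5ccccc5)cc(OCc5ccccc5)c3c2O[C@H](c2ccc(OCc5ccccc5)c(OCc5ccccc5)c2)[C@H](OC(=O)c2cc(OCc5ccccc5)c(OCc5ccccc5)c(OCc5ccccc5)c2)C3)c2c(OCc5ccccc5)cc(OCc5ccccc5)cc2O[C@@H]1c1ccc(OCc5ccccc5)c(OCc5ccccc5)c1)c1cc(OCc5ccccc5)c(OCc5ccccc5)c(OCc5ccccc5)c1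

F4 | step 7 | dimer 8 with a 4β-(benzothiazol-2-ylthio) group on C4 of the lower unit | O=C(O[C@@H]1[C@@H](Sc6nc7ccccc7s6)c2c(OCc5ccccc5)cc(OCc5ccccc5)c([C@@H]3c4c(OCc5ccccc5)cc(OCc5ccccc5)cc4O[C@H](c4ccc(OCc5ccccc5)c(OCc5ccccc5)c4)[C@H]3O)c2O[C@@H]1c1ccc(OCc5ccccc5)c(OCc5ccccc5)c1)c1cc(OCc5ccccc5)c(OCc5ccccc5)c(OCc5ccccc5)c1

F5 | step 9 | dimer 8 with the upper-unit C3 as a ketone | O=C(O[C@@H]1Cc2c(OCc5ccccc5)cc(OCc5ccccc5)c([C@@H]3c4c(OCc5ccccc5)cc(OCc5ccccc5)cc4O[C@H](c4ccc(OCc5ccccc5)c(OCc5ccccc5)c4)C3=O)c2O[C@@H]1c1ccc(OCc5ccccc5)c(OCc5ccccc5)c1)c1cc(OCc5ccccc5)c(OCc5ccccc5)c(OCc5ccccc5)c1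

F6 | step 9 | [tetra-O-benzylepicatechin]-(4α→8)-[hepta-O-benzylepicatechin 3-O-gallate]; upper unit 2α-aryl, 3α-OH, 4α-aryl | O=C(O[C@@H]1Cc2c(OCc5ccccc5)cc(OCc5ccccc5)c([C@@H]3c4c(OCc5ccccc5)cc(OCc5ccccc5)cc4O[C@H](c4ccc(OCc5ccccc5)c(OCc5ccccc5)c4)[C@@H]3O)c2O[C@@H]1c1ccc(OCc5ccccc5)c(OCc5ccccc5)c1)c1cc(OCc5ccccc5)c(OCc5ccccc5)c(OCc5ccccc5)c1

F7 | step 9 | dimer F6 with a 4β-(2-ethoxyethoxy) group on C4 of the lower unit | O=C(O[C@@H]1[C@@H](OCCOCC)c2c(OCc5ccccc5)cc(OCc5ccccc5)c([C@@H]3c4c(OCc5ccccc5)cc(OCc5ccccc5)cc4O[C@H](c4ccc(OCc5ccccc5)c(OCc5ccccc5)c4)[C@@H]3O)c2O[C@@H]1c1ccc(OCc5ccccc5)c(OCc5ccccc5)c1)c1cc(OCc5ccccc5)c(OCc5ccccc5)c(OCc5ccccc5)c1
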